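The oxepane (O1, C2 quaternary, C3 acetoxy, C4, C5, C6 alkylidene, C7) is disconnected at C6–C7. The key step exploits the vicinal oxygens on C2 and C3 and the unsubstituted C7 beside the exocyclic E alkene: the precursor holds the C2/C3 diol as a 1,3-dioxolane, whose acetal carbon is the future C7, and an E vinylsilane at C6. Acetyl chloride opens this temporary ring at the less hindered oxygen, which installs the C3 acetate and leaves an oxocarbenium ion on O1; ipso attack of the vinylsilane then closes the seven-membered ring and fixes the alkene geometry. The open chain comes from two B-alkyl Suzuki couplings and two allylborations.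

Key step: step 12

Remark: side-chain carbons are called C1′ to C8′ from the ring outwards; (−)-B-methoxydiisopinocampheylborane, cis-2-butene, allyl methoxymethyl ether, (Z)-1-bromo-2-ethoxyethene and 3-(trimethylsilyl)prop-2-yn-1-ol are assumed to be commercial.

Step 1
Reactants: 1 4-methylpent-3-en-1-ol
Product: 2 4-methylpent-3-enal
Conditions: Dess–Martin periodinane, pyridine, CH2Cl2, 0 °C; crude solution used at once
Reagents that add atoms: none
Why: Dess–Martin oxidation under pyridine buffer should give the β,γ-unsaturated aldehyde without shifting the double bond into conjugation.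

Step 2
Reactants: 2 4-methylpent-3-enal
Product: 3 (3R,4R)-3,7-dimethylocta-1,6-dien-4-ol
Conditions: cis-2-butene, n-BuLi, KOt-Bu, THF, −78 to −45 °C; (−)-B-methoxydiisopinocampheylborane, then BF3·OEt2, −78 °C; 2, −78 °C; NaOH, H2O2, 0 °C to rt
Reagents that add atoms: (Z)-crotyldiisopinocampheylborane, made in the flask from cis-2-butene (C/C=C\C), C/C=C\CB([C@@H]1C[C@@H]2C[C@H]([C@H]1C)C2(C)C)[C@@H]1C[C@@H]2C[C@H]([C@H]1C)C2(C)C
Why: Asymmetric crotylboration (Brown crotylation): the Z crotylborane reacts through a closed chair transition state, so the Z geometry should give the 3,4-syn pair and the isopinocampheyl groups derived from (+)-α-pinene should direct the allyl unit to the Si face of the aldehyde, which sets 3R and 4R.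

Step 3
Reactants: 3 (3R,4R)-3,7-dimethylocta-1,6-dien-4-ol
Product: 4 tert-butyl{[(3R,4R)-3,7-dimethylocta-1,6-dien-4-yl]oxy}diphenylsilane
Conditions: TBDPSCl, imidazole, DMAP (cat.), DMF, 40 °C
Reagents that add atoms: tert-butyl(chloro)diphenylsilane, CC(C)(C)[Si](Cl)(c1ccccc1)c1ccccc1
Why: Silylation of the secondary alcohol; the TBDPS ether is chosen because it should survive the Lewis acids of steps 8 and 12 and can be removed beside two acetates.

Step 4
Reactants: 4 tert-butyl{[(3R,4R)-3,7-dimethylocta-1,6-dien-4-yl]oxy}diphenylsilane; 5 (Z)-1-bromo-2-ethoxyethene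
Product: 8 (5R,6R)-6-[(tert-butyldiphenylsilyl)oxy]-5,9-dimethyldec-8-enal, via B-alkyl-9-BBN adduct 6 (not isolated), via Z enol ether 7 (not isolated)
Conditions: 9-BBN, THF, 0 °C to rt; then 5, Pd(dppf)Cl2 (5 mol %), Cs2CO3, DMF–H2O, rt; aqueous work-up, then 1 M HCl, THF, rt
Reagents that add atoms: water, O
Why: 9-BBN should hydroborate only the monosubstituted alkene of 4, the B-alkyl Suzuki–Miyaura coupling joins C2′ to the bromoalkene with retention, and acid hydrolysis of the enol ether unmasks the aldehyde two carbons beyond the former vinyl group; no stereocentre is touched.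

Step 5
Reactants: 8 (5R,6R)-6-[(tert-butyldiphenylsilyl)oxy]-5,9-dimethyldec-8-enal
Product: 9 (3R,4R,8R,9R)-9-[(tert-butyldiphenylsilyl)oxy]-3-(methoxymethoxy)-8,12-dimethyltrideca-1,11-dien-4-ol
Conditions: allyl methoxymethyl ether, s-BuLi, THF, −78 °C; (−)-B-methoxydiisopinocampheylborane, then BF3·OEt2, −78 °C; 8, −78 °C; NaOH, H2O2, 0 °C to rt
Reagents that add atoms: [(Z)-3-(methoxymethoxy)allyl]diisopinocampheylborane, made in the flask from allyl methoxymethyl ether (C=CCOCOC), COCO/C=C\CB([C@@H]1C[C@@H]2C[C@H]([C@H]1C)C2(C)C)[C@@H]1C[C@@H]2C[C@H]([C@H]1C)C2(C)C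
Why: γ-Alkoxyallylboration through the same closed transition state: the Z alkoxyallyl reagent should give the syn 3,4-diol monoether and Si-face attack fixes the ether-bearing carbon as R (the future C3); the carbinol centre is removed in step 6.

Step 6
Reactants: 9 (3R,4R,8R,9R)-9-[(tert-butyldiphenylsilyl)oxy]-3-(methoxymethoxy)-8,12-dimethyltrideca-1,11-dien-4-ol
Product: 10 (3R,8R,9R)-9-[(tert-butyldiphenylsilyl)oxy]-3-(methoxymethoxy)-8,12-dimethyltrideca-1,11-dien-4-one
Conditions: Dess–Martin periodinane, pyridine, CH2Cl2, 0 °C; crude ketone used at once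
Reagents that add atoms: none
Why: Dess–Martin oxidation is mild enough that the α-alkoxy β,γ-unsaturated ketone should form without enolisation, so the R centre next to the carbonyl is kept.

Step 7
Reactants: 10 (3R,8R,9R)-9-[(tert-butyldiphenylsilyl)oxy]-3-(methoxymethoxy)-8,12-dimethyltrideca-1,11-dien-4-one
Product: 11 (3R,4S,8R,9R)-9-[(tert-butyldiphenylsilyl)oxy]-3-(methoxymethoxy)-4,8,12-trimethyltrideca-1,11-dien-4-ol
Conditions: MeMgBr, Et2O–CH2Cl2, −78 °C
Reagents that add atoms: methylmagnesium bromide, C[Mg]Br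
Why: Chelation-controlled Grignard addition (Cram chelate): magnesium bridges the ketone oxygen and the methoxymethyl ether oxygen, and methyl adds to the face of the five-membered chelate that carries H, not vinyl, which sets the tertiary centre as S (the future C2) relative to 3R.

Step 8
Reactants: 11 (3R,4S,8R,9R)-9-[(tert-butyldiphenylsilyl)oxy]-3-(methoxymethoxy)-4,8,12-trimethyltrideca-1,11-dien-4-ol
Product: 12 (4R,5S)-5-{(4R,5R)-5-[(tert-butyldiphenylsilyl)oxy]-4,8-dimethylnon-7-en-1-yl}-4-ethenyl-5-methyl-1,3-dioxolane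
Conditions: TMSOTf (0.1 equiv), 4 Å molecular sieves, CH2Cl2, −40 to 0 °C; then Et3N
Reagents that add atoms: none
Why: Intramolecular transacetalization: the Lewis acid ionises the methoxymethyl ether to an oxocarbenium ion that the neighbouring tertiary hydroxyl captures in a five-membered ring with loss of methanol; neither stereocentre takes part.

Step 9
Reactants: 13 3-(trimethylsilyl)prop-2-yn-1-ol
Product: 14 (Z)-3-iodo-3-(trimethylsilyl)prop-2-en-1-ol
Conditions: NaAlH2(OCH2CH2OCH3)2 (Red-Al), Et2O, 0 °C to rt; then I2, −78 to 0 °C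
Reagents that add atoms: iodine, II
Why: Alkoxide-directed trans-hydroalumination places aluminium on the silicon-bearing carbon cis to the CH2O group and hydrogen on C2, and iodinolysis with retention should give the Z iodoalkene in which silicon is trans to CH2OH.

Step 10
Reactants: 12 (4R,5S)-5-{(4R,5R)-5-[(tert-butyldiphenylsilyl)oxy]-4,8-dimethylnon-7-en-1-yl}-4-ethenyl-5-methyl-1,3-dioxolane; 14 (Z)-3-iodo-3-(trimethylsilyl)prop-2-en-1-ol
Product: 16 (2E)-5-[(4R,5S)-5-{(4R,5R)-5-[(tert-butyldiphenylsilyl)oxy]-4,8-dimethylnon-7-en-1-yl}-5-methyl-1,3-dioxolan-4-yl]-3-(trimethylsilyl)pent-2-en-1-ol, via B-alkyl-9-BBN adduct 15 (not isolated)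
Conditions: 9-BBN, THF, rt; then 14, Pd(dppf)Cl2 (5 mol %), AsPh3, Cs2CO3, DMF–H2O, rt
Reagents that add atoms: none
Why: B-alkyl Suzuki–Miyaura coupling: 9-BBN should add only to the terminal alkene of 12 and the alkyl group replaces iodide with retention, so the E vinylsilane (silicon trans to CH2OH) is formed with C5 cis to CH2OH.

Step 11
Reactants: 16 (2E)-5-[(4R,5S)-5-{(4R,5R)-5-[(tert-butyldiphenylsilyl)oxy]-4,8-dimethylnon-7-en-1-yl}-5-methyl-1,3-dioxolan-4-yl]-3-(trimethylsilyl)pent-2-en-1-ol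
Product: 17 (2E)-5-[(4R,5S)-5-{(4R,5R)-5-[(tert-butyldiphenylsilyl)oxy]-4,8-dimethylnon-7-en-1-yl}-5-methyl-1,3-dioxolan-4-yl]-3-(trimethylsilyl)pent-2-en-1-yl acetate
Conditions: Ac2O, pyridine, DMAP (cat.), CH2Cl2, 0 °C to rt
Reagents that add atoms: acetic anhydride, CC(=O)OC(C)=O
Why: Acetylation of the only free hydroxyl installs the primary allylic acetate of the target before any Lewis acid is used.

Step 12
Reactants: 17 (2E)-5-[(4R,5S)-5-{(4R,5R)-5-[(tert-butyldiphenylsilyl)oxy]-4,8-dimethylnon-7-en-1-yl}-5-methyl-1,3-dioxolan-4-yl]-3-(trimethylsilyl)pent-2-en-1-yl acetate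
Product: 19 (2S,3R,6E)-6-(2-acetoxyethylidene)-2-{(4R,5R)-5-[(tert-butyldiphenylsilyl)oxy]-4,8-dimethylnon-7-en-1-yl}-2-methyloxepan-3-yl acetate, via chloromethyl ether acetate 18 (not isolated)
Conditions: AcCl (1.05 equiv), ZnCl2 (5 mol %), 2,6-di-tert-butyl-4-methylpyridine (0.3 equiv), CH2Cl2, 0 °C; then SnCl4 (0.5 equiv), −78 to −30 °C, 0.01 M
Reagents that add atoms: acetyl chloride, CC(=O)Cl
Why: Acetyl chloride with catalytic ZnCl2 acylates the less hindered dioxolane oxygen (the one on C3), and ring opening leaves the acetal carbon as a chloromethyl ether on the tertiary oxygen (acylative cleavage of a cyclic formal); SnCl4 then ionises this α-chloro ether to the oxocarbenium ion O1=C7H2. The vinylsilane attacks through its silicon-bearing carbon C6 (ipso), the β-silyl cation loses the silyl group as Me3SiCl, and the new C6–C7 bond closes the oxepane; the closest known reaction type is the vinylsilane-terminated cyclisation of α-alkoxycarbenium ions to alkylidene oxacycles. The seven-membered ring closes endo with respect to the C7=O1 bond (both atoms end up in the ring) and exo with respect to the vinylsilane C=C bond. No stereocentre is formed: C2 (S) and C3 (R) are carried over from 17 because only acetal C–O bonds break, and the E geometry of the exocyclic alkene follows from stereoretentive replacement of silicon in the E vinylsilane. The step needs acylation at the oxygen on C3 (the other regiochemistry would put the cation on that oxygen and give a tetrahydropyran), which the steric difference between a secondary and a fully substituted carbinol oxygen should secure, and it needs attack at C6 and not at the other alkene carbon, which the β-silicon effect secures; the side-chain alkene could only close a ten-membered ring and the TBDPS ether is chosen to withstand both Lewis acids.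

Step 13
Reactants: 19 (2S,3R,6E)-6-(2-acetoxyethylidene)-2-{(4R,5R)-5-[(tert-butyldiphenylsilyl)oxy]-4,8-dimethylnon-7-en-1-yl}-2-methyloxepan-3-yl acetate
Product: 20 (2S,3R,6E)-6-(2-acetoxyethylidene)-2-[(4R,5R)-5-hydroxy-4,8-dimethylnon-7-en-1-yl]-2-methyloxepan-3-yl acetate
Conditions: Bu4NF, AcOH (1:1), THF, 0 °C to rt
Reagents that add atoms: none
Why: Fluoride cleaves the Si–O bond of the silyl ether, and the acetic acid buffer should keep the medium from hydrolysing or shifting the two acetates; no stereocentre is touched.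

Compound list
1 | 4-methylpent-3-en-1-ol | CC(C)=CCCO | starting material
2 | 4-methylpent-3-enal | CC(C)=CCC=O | intermediate
3 | (3R,4R)-3,7-dimethylocta-1,6-dien-4-ol | C=C[C@@H](C)[C@H](O)CC=C(C)C | intermediate
4 | tert-butyl{[(3R,4R)-3,7-dimethylocta-1,6-dien-4-yl]oxy}diphenylsilane | C=C[C@@H](C)[C@H](O[Si](c1ccccc1)(c1ccccc1)C(C)(C)C)CC=C(C)C | intermediate
5 | (Z)-1-bromo-2-ethoxyethene | CCO/C=C\Br | starting material
6 | 9-{(3R,4R)-4-[(tert-butyldiphenylsilyl)oxy]-3,7-dimethyloct-6-en-1-yl}-9-borabicyclo[3.3.1]nonane (not isolated) | B1(CC[C@@H](C)[C@H](O[Si](c3ccccc3)(c3ccccc3)C(C)(C)C)CC=C(C)C)C2CCCC1CCC2 | intermediate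
7 | tert-butyl{[(1Z,5R,6R)-1-ethoxy-5,9-dimethyldeca-1,8-dien-6-yl]oxy}diphenylsilane (not isolated) | CCO/C=C\CC[C@@H](C)[C@H](O[Si](c1ccccc1)(c1ccccc1)C(C)(C)C)CC=C(C)C | intermediate
8 | (5R,6R)-6-[(tert-butyldiphenylsilyl)oxy]-5,9-dimethyldec-8-enal | O=CCCC[C@@H](C)[C@H](O[Si](c1ccccc1)(c1ccccc1)C(C)(C)C)CC=C(C)C | intermediate
9 | (3R,4R,8R,9R)-9-[(tert-butyldiphenylsilyl)oxy]-3-(methoxymethoxy)-8,12-dimethyltrideca-1,11-dien-4-ol | C=C[C@@H](OCOC)[C@H](O)CCC[C@@H](C)[C@H](O[Si](c1ccccc1)(c1ccccc1)C(C)(C)C)CC=C(C)C | intermediate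
10 | (3R,8R,9R)-9-[(tert-butyldiphenylsilyl)oxy]-3-(methoxymethoxy)-8,12-dimethyltrideca-1,11-dien-4-one | C=C[C@@H](OCOC)C(=O)CCC[C@@H](C)[C@H](O[Si](c1ccccc1)(c1ccccc1)C(C)(C)C)CC=C(C)C | intermediate
11 | (3R,4S,8R,9R)-9-[(tert-butyldiphenylsilyl)oxy]-3-(methoxymethoxy)-4,8,12-trimethyltrideca-1,11-dien-4-ol | C=C[C@@H](OCOC)[C@@](C)(O)CCC[C@@H](C)[C@H](O[Si](c1ccccc1)(c1ccccc1)C(C)(C)C)CC=C(C)C | intermediate
12 | (4R,5S)-5-{(4R,5R)-5-[(tert-butyldiphenylsilyl)oxy]-4,8-dimethylnon-7-en-1-yl}-4-ethenyl-5-methyl-1,3-dioxolane | C=C[C@H]1OCO[C@@]1(C)CCC[C@@H](C)[C@H](O[Si](c2ccccc2)(c2ccccc2)C(C)(C)C)CC=C(C)C | intermediate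
13 | 3-(trimethylsilyl)prop-2-yn-1-ol | C[Si](C)(C)C#CCO | starting material
14 | (Z)-3-iodo-3-(trimethylsilyl)prop-2-en-1-ol | OC/C=C(I)/[Si](C)(C)C | intermediate
15 | 9-{2-[(4R,5S)-5-{(4R,5R)-5-[(tert-butyldiphenylsilyl)oxy]-4,8-dimethylnon-7-en-1-yl}-5-methyl-1,3-dioxolan-4-yl]ethyl}-9-borabicyclo[3.3.1]nonane (not isolated) | B1(CC[C@H]3OCO[C@@]3(C)CCC[C@@H](C)[C@H](O[Si](c4ccccc4)(c4ccccc4)C(C)(C)C)CC=C(C)C)C2CCCC1CCC2 | intermediate
16 | (2E)-5-[(4R,5S)-5-{(4R,5R)-5-[(tert-butyldiphenylsilyl)oxy]-4,8-dimethylnon-7-en-1-yl}-5-methyl-1,3-dioxolan-4-yl]-3-(trimethylsilyl)pent-2-en-1-ol | OC/C=C(CC[C@H]1OCO[C@@]1(C)CCC[C@@H](C)[C@H](O[Si](c2ccccc2)(c2ccccc2)C(C)(C)C)CC=C(C)C)/[Si](C)(C)C | intermediate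
17 | (2E)-5-[(4R,5S)-5-{(4R,5R)-5-[(tert-butyldiphenylsilyl)oxy]-4,8-dimethylnon-7-en-1-yl}-5-methyl-1,3-dioxolan-4-yl]-3-(trimethylsilyl)pent-2-en-1-yl acetate | CC(=O)OC/C=C(CC[C@H]1OCO[C@@]1(C)CCC[C@@H](C)[C@H](O[Si](c2ccccc2)(c2ccccc2)C(C)(C)C)CC=C(C)C)/[Si](C)(C)C | intermediate
18 | (2E,6R,7S,11R,12R)-6-acetoxy-12-[(tert-butyldiphenylsilyl)oxy]-7-(chloromethoxy)-7,11,15-trimethyl-3-(trimethylsilyl)hexadeca-2,14-dien-1-yl acetate (not isolated) | CC(=O)OC/C=C(CC[C@@H](OC(C)=O)[C@@](C)(OCCl)CCC[C@@H](C)[C@H](O[Si](c1ccccc1)(c1ccccc1)C(C)(C)C)CC=C(C)C)/[Si](C)(C)C | intermediate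
19 | (2S,3R,6E)-6-(2-acetoxyethylidene)-2-{(4R,5R)-5-[(tert-butyldiphenylsilyl)oxy]-4,8-dimethylnon-7-en-1-yl}-2-methyloxepan-3-yl acetate | CC(=O)OC/C=C1\CC[C@@H](OC(C)=O)[C@](C)(CCC[C@@H](C)[C@H](O[Si](c2ccccc2)(c2ccccc2)C(C)(C)C)CC=C(C)C)OC1 | intermediate
20 | (2S,3R,6E)-6-(2-acetoxyethylidene)-2-[(4R,5R)-5-hydroxy-4,8-dimethylnon-7-en-1-yl]-2-methyloxepan-3-yl acetate | CC(=O)OC/C=C1\CC[C@@H](OC(C)=O)[C@](C)(CCC[C@@H](C)[C@H](O)CC=C(C)C)OC1 | target

Total step count: 13. Longest linear sequence: 12 steps (from 1 through steps 1–8 and 10–13); step 9 is the one-step side branch to 14.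

Steps most likely to fail

Step 12 (key step). Acylation could occur at the hindered oxygen and lead to six-membered ring closure, the tertiary C2–O bond could ionise, the silyl group could be lost from the alkene by stray acid before the C–C bond forms, or residual AcCl could acylate an alkene once SnCl4 is present. The fallback separates acetal opening from ring closure and sets out from 17: the opening is run alone (AcCl, ZnCl2 cat., CH2Cl2, 0 °C) and the chloromethyl ether is quenched with 2-methoxyethanol and i-Pr2NEt to give the isolable (2E,6R,7S,11R,12R)-6-acetoxy-12-[(tert-butyldiphenylsilyl)oxy]-7-[(2-methoxyethoxy)methoxy]-7,11,15-trimethyl-3-(trimethylsilyl)hexadeca-2,14-dien-1-yl acetate F1, which can be freed of any regioisomer by chromatography. F1 is then cyclised with SnCl4 (2 equiv, CH2Cl2, −20 °C), where bidentate binding of tin to the acetal side chain releases the same oxocarbenium ion with no acylating agent present, and the route is rejoined at 19.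

Step 8. Ionisation of the methoxymethyl ether could stall, acetal exchange could become intermolecular, or the acid could attack the trisubstituted alkene. The fallback replaces the acid-driven ring closure by deprotection and base-mediated ring formation and sets out from 11: thiol-assisted removal of the methoxymethyl group (ZnBr2, n-PrSH, CH2Cl2, 0 °C) should give (3R,4S,8R,9R)-9-[(tert-butyldiphenylsilyl)oxy]-4,8,12-trimethyltrideca-1,11-diene-3,4-diol F2, and double O-alkylation of F2 (CH2Br2, NaH, DMF, 0 °C to rt) returns to 12.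

Step 10. Transmetalation onto the hindered α-silyl alkenylpalladium species could be slow, so that β-hydride elimination or protodeboronation of the alkylborane takes over. The fallback changes the nucleophile to an organozinc made from a halide and sets out from 12: hydroboration–oxidation (9-BBN; NaOH, H2O2) should give 2-[(4R,5S)-5-{(4R,5R)-5-[(tert-butyldiphenylsilyl)oxy]-4,8-dimethylnon-7-en-1-yl}-5-methyl-1,3-dioxolan-4-yl]ethan-1-ol F3, iodination (I2, PPh3, imidazole, CH2Cl2) the corresponding primary iodide F4, and zinc insertion (Zn dust, LiCl, THF) the alkylzinc iodide F5. Negishi coupling of F5 with the sodium alkoxide of 14 (NaH; Pd2(dba)3, SPhos, THF, rt) returns to 16.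

Further compounds
F1 | step 12 | (2E,6R,7S,11R,12R)-6-acetoxy-12-[(tert-butyldiphenylsilyl)oxy]-7-[(2-methoxyethoxy)methoxy]-7,11,15-trimethyl-3-(trimethylsilyl)hexadeca-2,14-dien-1-yl acetate | CC(=O)OC/C=C(CC[C@@H](OC(C)=O)[C@@](C)(OCOCCOC)CCC[C@@H](C)[C@H](O[Si](c1ccccc1)(c1ccccc1)C(C)(C)C)CC=C(C)C)/[Si](C)(C)C
F2 | step 8 | (3R,4S,8R,9R)-9-[(tert-butyldiphenylsilyl)oxy]-4,8,12-trimethyltrideca-1,11-diene-3,4-diol | C=C[C@@H](O)[C@@](C)(O)CCC[C@@H](C)[C@H](O[Si](c1ccccc1)(c1ccccc1)C(C)(C)C)CC=C(C)C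
F3 | step 10 | 2-[(4R,5S)-5-{(4R,5R)-5-[(tert-butyldiphenylsilyl)oxy]-4,8-dimethylnon-7-en-1-yl}-5-methyl-1,3-dioxolan-4-yl]ethan-1-ol | OCC[C@H]1OCO[C@@]1(C)CCC[C@@H](C)[C@H](O[Si](c2ccccc2)(c2ccccc2)C(C)(C)C)CC=C(C)C
F4 | step 10 | (4R,5S)-5-{(4R,5R)-5-[(tert-butyldiphenylsilyl)oxy]-4,8-dimethylnon-7-en-1-yl}-4-(2-iodoethyl)-5-methyl-1,3-dioxolane | ICC[C@H]1OCO[C@@]1(C)CCC[C@@H](C)[C@H](O[Si](c2ccccc2)(c2ccccc2)C(C)(C)C)CC=C(C)C
F5 | step 10 | {2-[(4R,5S)-5-{(4R,5R)-5-[(tert-butyldiphenylsilyl)oxy]-4,8-dimethylnon-7-en-1-yl}-5-methyl-1,3-dioxolan-4-yl]ethyl}zinc iodide (not isolated) | I[Zn]CC[C@H]1OCO[C@@]1(C)CCC[C@@H](C)[C@H](O[Si](c2ccccc2)(c2ccccc2)C(C)(C)C)CC=C(C)C
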